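Assumption: the target has no stereocentre, so "single enantiomer" is read as the single (E,E) geometric isomer shown. Both alkenes are carried in unchanged from (E)-caffeic acid.

## Retrosynthetic overview

- (E)-Caffeic acid (1) supplies both aryl rings and both E alkenes ready-made; no ring is formed anywhere in the route.
- Key disconnections are the two amide C–N bonds: 1 is activated by DCC, through its O-acylisourea (2), as the isolable N-hydroxysuccinimide ester (3).
- Spermidine (4) is acylated at its two primary amines only, through the mono-amides (5, 6), to give the target (7). The secondary N4 is left free by kinetic selectivity, so no protecting groups are used.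

## Route

Step 1
Reactants: 1 (E)-caffeic acid [(2E)-3-(3,4-dihydroxyphenyl)prop-2-enoic acid]
Product: 3 (E)-caffeic acid N-hydroxysuccinimide ester, via O-caffeoyl-N,N'-dicyclohexylisourea 2 (not isolated)
Conditions: N-hydroxysuccinimide (1.1 equiv), DCC (1.05 equiv), dry THF, N2, 0 °C → rt, 16 h; filter, recrystallise (EtOAc/hexane)
Reagents that add atoms: N-hydroxysuccinimide, O=C1CCC(=O)N1O
Why: Carbodiimide (Steglich-type) active-ester formation: the acid adds to DCC to give O-acylisourea 2, which the acidic, alpha-effect nucleophile N-hydroxysuccinimide intercepts much faster than the un-ionised catechol hydroxyls (no base present), and the E alkene is not touched.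

Step 2
Reactants: 3 (E)-caffeic acid N-hydroxysuccinimide ester (2.0 equiv); 4 spermidine [N-(3-aminopropyl)butane-1,4-diamine] (1.0 equiv)
Product: 7 N1,N8-bis(caffeoyl)spermidine, via N1-caffeoylspermidine 5 (not isolated), via N8-caffeoylspermidine 6 (not isolated)
Conditions: 3 in THF added over 2 h to 4 in degassed DMF, Ar, −20 °C → rt, 12 h; C18 reversed-phase chromatography (H2O/MeOH)
Reagents that add atoms: none
Why: Chemoselective aminolysis of an N-hydroxysuccinimide active ester: at low temperature and with slow addition the unhindered primary amines react far faster than the hindered secondary N4 (which also ends up protonated by the liberated weak acid), neutral phenols are not acylated, and the E geometry is simply retained from 3.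

## Compound list

1 | (E)-caffeic acid, (2E)-3-(3,4-dihydroxyphenyl)prop-2-enoic acid | O=C(O)/C=C/c1ccc(O)c(O)c1 | starting material
2 | O-[(E)-caffeoyl]-N,N'-dicyclohexylisourea | O=C(/C=C/c1ccc(O)c(O)c1)OC(=NC1CCCCC1)NC1CCCCC1 | intermediate
3 | (E)-caffeic acid N-hydroxysuccinimide ester, 2,5-dioxopyrrolidin-1-yl (2E)-3-(3,4-dihydroxyphenyl)prop-2-enoate | O=C(/C=C/c1ccc(O)c(O)c1)ON1C(=O)CCC1=O | intermediate
4 | spermidine, N-(3-aminopropyl)butane-1,4-diamine | NCCCCNCCCN | starting material
5 | N1-[(E)-caffeoyl]spermidine (amide on the aminopropyl nitrogen) | O=C(/C=C/c1ccc(O)c(O)c1)NCCCNCCCCN | intermediate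
6 | N8-[(E)-caffeoyl]spermidine (amide on the aminobutyl nitrogen) | O=C(/C=C/c1ccc(O)c(O)c1)NCCCCNCCCN | intermediate
7 | N1,N8-bis[(E)-caffeoyl]spermidine, (2E)-3-(3,4-dihydroxyphenyl)-N-[4-({3-[(2E)-3-(3,4-dihydroxyphenyl)prop-2-enamido]propyl}amino)butyl]prop-2-enamide | O=C(/C=C/c1ccc(O)c(O)c1)NCCCCNCCCNC(=O)/C=C/c1ccc(O)c(O)c1 | target

## Summary

Total step count: 2.
Longest linear sequence: 2 (1 → 3 → 7).

## Steps most likely to fail

The route has only two steps, so both are ranked and there is no third.

Most likely, step 2. The risks are acylation at N4 (tris-amide and regio-mixtures), incomplete bis-acylation, and catechol oxidation or O-acylation in the basic amine medium. The fallback protects N4 and sets out from 4, coming back to the route at 7. Spermidine 4 is treated with ethyl trifluoroacetate (2.0 equiv, MeOH, 0 °C → rt), which acylates only the primary amines to give N1,N8-bis(trifluoroacetyl)spermidine F1. Boc2O in the same pot then gives N4-Boc-N1,N8-bis(trifluoroacetyl)spermidine F2. K2CO3 in MeOH/H2O removes both trifluoroacetyl groups to give N4-Boc-spermidine F3, which has only primary amines free. F3 is acylated with ester 3 (2.0 equiv, DMF, rt) to N4-Boc-N1,N8-bis(caffeoyl)spermidine F4. HCl in dioxane (0 °C → rt, then neutralisation) removes the Boc group and delivers 7.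

Second, step 1. The risks are that the free catechol hydroxyls compete for the O-acylisourea (oligo-esters), that it rearranges to an N-acylurea, or that the ester cannot be freed from urea. The fallback masks the catechol and sets out from 1, coming back to the route at 7. Acid 1 is silylated (TBSCl 3.3 equiv, imidazole, DMF) to tert-butyldimethylsilyl (E)-3,4-bis(tert-butyldimethylsilyloxy)cinnamate F5. AcOH/THF/H2O cleaves only the silyl ester to give (E)-3,4-bis(tert-butyldimethylsilyloxy)cinnamic acid F6. EDC·HCl and N-hydroxysuccinimide in CH2Cl2 convert F6 into its N-hydroxysuccinimide ester F7. F7 (2.0 equiv) acylates spermidine 4 (CH2Cl2, −20 °C → rt) to N1,N8-bis[(E)-3,4-bis(tert-butyldimethylsilyloxy)cinnamoyl]spermidine F8. Et3N·3HF in THF removes the four silyl groups and the sequence arrives at 7.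

## Further compounds

F1 | step 2 | N1,N8-bis(trifluoroacetyl)spermidine | O=C(NCCCCNCCCNC(=O)C(F)(F)F)C(F)(F)F
F2 | step 2 | N4-Boc-N1,N8-bis(trifluoroacetyl)spermidine | O=C(NCCCCN(CCCNC(=O)C(F)(F)F)C(=O)OC(C)(C)C)C(F)(F)F
F3 | step 2 | N4-Boc-spermidine, tert-butyl (4-aminobutyl)(3-aminopropyl)carbamate | NCCCCN(CCCN)C(=O)OC(C)(C)C
F4 | step 2 | N4-Boc-N1,N8-bis[(E)-caffeoyl]spermidine | O=C(/C=C/c1ccc(O)c(O)c1)NCCCCN(CCCNC(=O)/C=C/c1ccc(O)c(O)c1)C(=O)OC(C)(C)C
F5 | step 1 | tert-butyldimethylsilyl (E)-3,4-bis(tert-butyldimethylsilyloxy)cinnamate | CC(C)(C)[Si](C)(C)OC(=O)/C=C/c1ccc(O[Si](C)(C)C(C)(C)C)c(O[Si](C)(C)C(C)(C)C)c1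
F6 | step 1 | (E)-3,4-bis(tert-butyldimethylsilyloxy)cinnamic acid | O=C(O)/C=C/c1ccc(O[Si](C)(C)C(C)(C)C)c(O[Si](C)(C)C(C)(C)C)c1
F7 | step 1 | (E)-3,4-bis(tert-butyldimethylsilyloxy)cinnamic acid N-hydroxysuccinimide ester | O=C(/C=C/c1ccc(O[Si](C)(C)C(C)(C)C)c(O[Si](C)(C)C(C)(C)C)c1)ON1C(=O)CCC1=O
F8 | step 1 | N1,N8-bis[(E)-3,4-bis(tert-butyldimethylsilyloxy)cinnamoyl]spermidine | O=C(/C=C/c1ccc(O[Si](C)(C)C(C)(C)C)c(O[Si](C)(C)C(C)(C)C)c1)NCCCCNCCCNC(=O)/C=C/c1ccc(O[Si](C)(C)C(C)(C)C)c(O[Si](C)(C)C(C)(C)C)c1
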